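**Retrosynthetic overview**
- Feature: the all-trans oxolane splits into two pieces. O1–C5–C4 (ring B, 3,4,5-trimethoxyphenyl, on C5; CH2OH arm on C4) maps onto the O–C–C of a trans-2-aryl-3-vinyloxirane, with the vinyl group as the masked arm. C2–C3 (ring A, 4-hydroxy-3,5-dimethoxyphenyl, on C2; arm on C3) maps onto the C=C bond of an arylidene Meldrum's acid made from syringaldehyde.
- Key disconnection: O1–C2 and C3–C4 are cut together. This is a zerovalent-palladium formal (3+2) annulation of vinyloxirane 6 with acceptor 10, and it closes the oxolane, the only ring built and kept.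
- Oxirane 6 comes from 3,4,5-trimethoxycinnamic acid by Sharpless epoxidation, oxidation and Wittig methylenation. Acceptor 10 comes from O-benzylsyringaldehyde by Knoevenagel condensation.
- After the annulation the spiro Meldrum's acid loses one carboxyl and C3 is equilibrated trans to both neighbours. The vinyl group is then cut to the C4 arm, both arms are reduced, and the benzyl ether is removed.

Key step: step 8

Remark: the oxolane locants of the target (O1, C2 with ring A, C3, C4, C5 with ring B) are used for all ring compounds and for the carbons that become them. The target is read as (2R,3S,4S,5R), all-trans.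

**Step 1**
Reactants: 1 (E)-3,4,5-trimethoxycinnamic acid
Product: 2 methyl (E)-3-(3,4,5-trimethoxyphenyl)prop-2-enoate
Conditions: MeOH, H2SO4 (catalytic), reflux
Reagents that add atoms: methanol, CO
Why: Fischer esterification in excess methanol converts the unhindered conjugated acid cleanly, forms no stereocentre and leaves the E alkene alone.

**Step 2**
Reactants: 2 methyl (E)-3-(3,4,5-trimethoxyphenyl)prop-2-enoate
Product: 3 (E)-3-(3,4,5-trimethoxyphenyl)prop-2-en-1-ol
Conditions: i-Bu2AlH (2.5 equiv), CH2Cl2, -78 to 0 °C; aq potassium sodium tartrate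
Reagents that add atoms: none
Why: Hydride reduction of the enoate with i-Bu2AlH goes by two 1,2-additions at low temperature, so the ester becomes the allylic alcohol while the E alkene and the aryl methyl ethers survive.

**Step 3**
Reactants: 3 (E)-3-(3,4,5-trimethoxyphenyl)prop-2-en-1-ol
Product: 4 [(2S,3S)-3-(3,4,5-trimethoxyphenyl)oxiran-2-yl]methanol
Conditions: Ti(O-i-Pr)4 (10 mol %), L-(+)-diisopropyl tartrate (12 mol %), t-BuOOH (2 equiv, in decane), 4 Å molecular sieves, CH2Cl2, -20 °C; NaOH in brine, 0 °C
Reagents that add atoms: tert-butyl hydroperoxide, CC(C)(C)OO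
Why: Sharpless asymmetric epoxidation, in which the titanium tartrate complex binds the allylic alcohol and the peroxide and, with the L-(+)-tartrate, delivers oxygen to the alkene face that gives the (2S,3S)-epoxy alcohol, so fixing C5 and the provisional C4 centre, while sieves, low temperature and a basic work-up guard the aryl oxirane, whose para methoxy group is twisted out of conjugation by its two neighbours and therefore activates the benzylic C–O bond only moderately.

**Step 4**
Reactants: 4 [(2S,3S)-3-(3,4,5-trimethoxyphenyl)oxiran-2-yl]methanol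
Product: 5 (2R,3S)-3-(3,4,5-trimethoxyphenyl)oxirane-2-carbaldehyde
Conditions: SO3·pyridine (3 equiv), DMSO, Et3N, CH2Cl2, 0 °C
Reagents that add atoms: none
Why: Parikh–Doering oxidation, an activated-DMSO oxidation run under basic and non-aqueous conditions, stops at the aldehyde and spares the acid-labile oxirane, and both stereocentres are kept (the C2 descriptor changes to R only because the formyl group outranks C3).

**Step 5**
Reactants: 5 (2R,3S)-3-(3,4,5-trimethoxyphenyl)oxirane-2-carbaldehyde
Product: 6 (2S,3S)-2-(3,4,5-trimethoxyphenyl)-3-vinyloxirane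
Conditions: MePPh3Br, KN(SiMe3)2, THF, -78 to 0 °C; Et3N-washed silica
Reagents that add atoms: methyltriphenylphosphonium bromide, C[P+](c1ccccc1)(c1ccccc1)c1ccccc1.[Br-]
Why: Wittig methylenation with the unstabilised ylide is faster at low temperature than enolisation or opening of the epoxy aldehyde, so the trans-oxirane and both of its centres are carried unchanged into the vinyloxirane.

**Step 6**
Reactants: 7 syringaldehyde (4-hydroxy-3,5-dimethoxybenzaldehyde)
Product: 8 4-(benzyloxy)-3,5-dimethoxybenzaldehyde
Conditions: BnBr, K2CO3, DMF, 60 °C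
Reagents that add atoms: benzyl bromide, BrCc1ccccc1
Why: Williamson ether synthesis on the acidic syringyl phenoxide caps the phenol with a group that tolerates palladium catalysis, methoxide, periodate and LiAlH4.

**Step 7**
Reactants: 8 4-(benzyloxy)-3,5-dimethoxybenzaldehyde; 9 Meldrum's acid (2,2-dimethyl-1,3-dioxane-4,6-dione)
Product: 10 5-[4-(benzyloxy)-3,5-dimethoxybenzylidene]-2,2-dimethyl-1,3-dioxane-4,6-dione
Conditions: pyrrolidine (10 mol %), AcOH (10 mol %), toluene, rt
Reagents that add atoms: none
Why: Knoevenagel condensation of a non-enolisable aryl aldehyde with the very acidic Meldrum's acid under amine–acid catalysis gives the arylidene, which has no E/Z issue because its two carbonyl arms are alike.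

**Step 8**
Reactants: 6 (2S,3S)-2-(3,4,5-trimethoxyphenyl)-3-vinyloxirane; 10 5-[4-(benzyloxy)-3,5-dimethoxybenzylidene]-2,2-dimethyl-1,3-dioxane-4,6-dione
Product: 13 (1S,3R,4R)-1-[4-(benzyloxy)-3,5-dimethoxyphenyl]-4-ethenyl-8,8-dimethyl-3-(3,4,5-trimethoxyphenyl)-2,7,9-trioxaspiro[4.5]decane-6,10-dione, via (allyl)Pd(PPh3)2 alkoxide zwitterion 11 (not isolated), via oxa-Michael adduct 12 (not isolated)
Conditions: Pd(PPh3)4 (5 mol %), 10 (1.2 equiv), degassed THF, 40 °C, 6 added slowly
Reagents that add atoms: none
Why: Oxidative addition of the zerovalent palladium catalyst takes place at the allylic C4–O bond of 6 from the face opposite to oxygen, whereas the benzylic C5–O bond is not part of the allyl system and keeps its configuration; the alkoxide of 11 then adds reversibly to the arylidene carbon of 10 (O1–C2, oxa-Michael) and the Meldrum's acid carbanion of 12 alkylates the inner allyl carbon (C3–C4). The closest known reaction type is the Pd(PPh3)4-catalysed formal (3+2) cycloaddition of vinyloxiranes with doubly activated alkenes such as arylidene malononitriles and alkylidene Meldrum's acids, applied here to an aryl-bearing oxirane and an electron-rich arylidene. The oxolane closes by a 5-exo allylic alkylation, which the short O1–C2–C3 tether favours over 7-endo attack at the CH2 terminus. At C4 the stabilised carbanion arrives on the allyl face remote from the metal, so the inversion of the ionisation is undone by a second one and the vinyl group comes out opposite to ring B; should the allyl faces exchange through the sigma-allyl form at the CH2 terminus, the closure towards the 4,5-cis isomer would press ring B against the metal, so C5 steers to the same product. C2 is decided under Curtin–Hammett conditions in the closure, where allylic strain against the flat Meldrum's acid enolate holds C2–H in the enolate plane and ring A pseudo-equatorial, and where a closure staggered about the forming C3–C4 bond lets both aryl groups be pseudo-equatorial only in the 2,5-trans isomer, but this is the least secure selectivity of the route and any C2 epimer has to be removed here by chromatography, because C3 is later set by equilibration against both of its neighbours. Capture of 11 must also outrun its hydride-shift isomerisation to an aryl ketone or dienol, which the very electrophilic acceptor in slight excess, the slow addition of 6 and the benzyl cap on ring A (no acidic proton, no push-pull deactivation) should secure; C3 of 13 carries two identical carbonyl arms and is not yet a stereocentre.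

**Step 9**
Reactants: 13 spiro Meldrum's acid oxolane
Product: 16 methyl (2R,3R,4R,5R)-2-[4-(benzyloxy)-3,5-dimethoxyphenyl]-4-ethenyl-5-(3,4,5-trimethoxyphenyl)oxolane-3-carboxylate, via malonic half-ester 14 (not isolated), via C3-epimeric ester mixture 15 (not isolated)
Conditions: NaOMe (1.2 equiv), MeOH–THF, 0 °C to rt, then cold 1 M HCl to pH 3 and extraction; DMSO, 130 °C; then NaOMe (0.2 equiv), MeOH, 40 °C
Reagents that add atoms: sodium methoxide, C[O-].[Na+]
Why: Acyl opening of the Meldrum's acid ring by methoxide (loss of acetone), thermal decarboxylation of the malonic half-ester and base epimerisation of the alpha-centre follow one another, and although protonation of the enol on its open face may first give the 2,3-cis,3,4-cis ester, methoxide drains 15 into 16, the only isomer whose ester is trans to both ring A at C2 and the vinyl group at C4, while loss of O1 by beta-elimination is held back because it is the reverse of a 5-endo-trig closure.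

**Step 10**
Reactants: 16 all-trans 4-ethenyl methyl ester
Product: 18 methyl (2R,3R,4R,5R)-2-[4-(benzyloxy)-3,5-dimethoxyphenyl]-4-formyl-5-(3,4,5-trimethoxyphenyl)oxolane-3-carboxylate, via vicinal diol 17 (not isolated)
Conditions: OsO4 (2 mol %), NaIO4 (4 equiv), 2,6-lutidine (2 equiv), 1,4-dioxane–H2O (3:1), rt; used crude
Reagents that add atoms: osmium tetroxide, O=[Os](=O)(=O)=O; sodium periodate (reoxidant that makes good the oxygen), [Na+].[O-]I(=O)(=O)=O
Why: Lemieux–Johnson oxidation, in which OsO4 dihydroxylates the only alkene to diol 17 and NaIO4 cleaves it in the same flask, is preferred to ozonolysis because of the two electron-rich arenes, and 2,6-lutidine keeps the medium mild enough that the C4 formyl group stays in its already favoured position trans to both neighbours.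

**Step 11**
Reactants: 18 4-formyl methyl ester
Product: 19 [(2R,3S,4S,5R)-2-[4-(benzyloxy)-3,5-dimethoxyphenyl]-5-(3,4,5-trimethoxyphenyl)oxolane-3,4-diyl]dimethanol
Conditions: LiAlH4 (3 equiv), THF, 0 °C to rt; aqueous NaOH work-up
Reagents that add atoms: none
Why: LiAlH4 reduces the aldehyde and the ester in one operation to the two primary alcohols faster than either alpha-centre can epimerise, and the aryl ethers and the oxolane are inert to it.

**Step 12**
Reactants: 19 O-benzyl diol
Product: 20 [(2R,3S,4S,5R)-2-(4-hydroxy-3,5-dimethoxyphenyl)-5-(3,4,5-trimethoxyphenyl)oxolane-3,4-diyl]dimethanol (target)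
Conditions: H2 (1 atm), 10% Pd/C, EtOAc–MeOH, rt, stopped when 19 is consumed
Reagents that add atoms: none
Why: Catalytic hydrogenolysis cleaves the primary, unhindered benzylic C–O bond of the phenolic benzyl ether far faster than the two secondary, ring-bound benzylic C–O bonds at C2 and C5 under one atmosphere of hydrogen, so the oxolane and all four stereocentres are kept.

**Compound list**
1 | (E)-3,4,5-trimethoxycinnamic acid | COc1cc(/C=C/C(=O)O)cc(OC)c1OC | starting material
2 | methyl (E)-3-(3,4,5-trimethoxyphenyl)prop-2-enoate | COc1cc(/C=C/C(=O)OC)cc(OC)c1OC | intermediate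
3 | (E)-3-(3,4,5-trimethoxyphenyl)prop-2-en-1-ol | COc1cc(/C=C/CO)cc(OC)c1OC | intermediate
4 | [(2S,3S)-3-(3,4,5-trimethoxyphenyl)oxiran-2-yl]methanol | O1[C@@H](c2cc(OC)c(OC)c(OC)c2)[C@@H]1CO | intermediate
5 | (2R,3S)-3-(3,4,5-trimethoxyphenyl)oxirane-2-carbaldehyde | O1[C@@H](c2cc(OC)c(OC)c(OC)c2)[C@@H]1C=O | intermediate
6 | (2S,3S)-2-(3,4,5-trimethoxyphenyl)-3-vinyloxirane (trans) | O1[C@@H](c2cc(OC)c(OC)c(OC)c2)[C@@H]1C=C | intermediate
7 | syringaldehyde | COc1cc(C=O)cc(OC)c1O | starting material
8 | 4-(benzyloxy)-3,5-dimethoxybenzaldehyde | COc1cc(C=O)cc(OC)c1OCc1ccccc1 | intermediate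
9 | Meldrum's acid | CC1(C)OC(=O)CC(=O)O1 | starting material
10 | 5-[4-(benzyloxy)-3,5-dimethoxybenzylidene]-2,2-dimethyl-1,3-dioxane-4,6-dione | COc1cc(C=C2C(=O)OC(C)(C)OC2=O)cc(OC)c1OCc1ccccc1 | intermediate
11 | (allyl)Pd(PPh3)2 cation with C5 alkoxide, C5 configuration kept, drawn as its terminal sigma-allyl form | [O-][C@@H](c1cc(OC)c(OC)c(OC)c1)/C=C/C[Pd-]([P+](c1ccccc1)(c1ccccc1)c1ccccc1)[P+](c1ccccc1)(c1ccccc1)c1ccccc1 | intermediate
12 | oxa-Michael adduct of 11 and 10: Meldrum's acid carbanion at C3 and (allyl)Pd(PPh3)2 cation, C2 epimers in equilibrium, drawn as sigma-allyl form | COc1cc(C(O[C@@H](c2cc(OC)c(OC)c(OC)c2)/C=C/C[Pd-]([P+](c2ccccc2)(c2ccccc2)c2ccccc2)[P+](c2ccccc2)(c2ccccc2)c2ccccc2)[C-]2C(=O)OC(C)(C)OC2=O)cc(OC)c1OCc1ccccc1 | intermediate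
13 | (1S,3R,4R)-1-[4-(benzyloxy)-3,5-dimethoxyphenyl]-4-ethenyl-8,8-dimethyl-3-(3,4,5-trimethoxyphenyl)-2,7,9-trioxaspiro[4.5]decane-6,10-dione (ring A at C2 trans to ring B at C5, vinyl at C4 trans to ring B) | COc1cc([C@@H]2O[C@@H](c3cc(OC)c(OC)c(OC)c3)[C@H](C=C)C24C(=O)OC(C)(C)OC4=O)cc(OC)c1OCc1ccccc1 | intermediate
14 | 3-(methoxycarbonyl)oxolane-3-carboxylic acid from 13 (C3 undefined, other centres as in 13) | COc1cc([C@@H]2O[C@@H](c3cc(OC)c(OC)c(OC)c3)[C@H](C=C)C2(C(=O)O)C(=O)OC)cc(OC)c1OCc1ccccc1 | intermediate
15 | methyl 2-[4-(benzyloxy)-3,5-dimethoxyphenyl]-4-ethenyl-5-(3,4,5-trimethoxyphenyl)oxolane-3-carboxylate, C3 epimers (2R,4R,5R) | COc1cc([C@@H]2O[C@@H](c3cc(OC)c(OC)c(OC)c3)[C@H](C=C)C2C(=O)OC)cc(OC)c1OCc1ccccc1 | intermediate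
16 | methyl (2R,3R,4R,5R)-2-[4-(benzyloxy)-3,5-dimethoxyphenyl]-4-ethenyl-5-(3,4,5-trimethoxyphenyl)oxolane-3-carboxylate (all-trans) | COc1cc([C@@H]2O[C@@H](c3cc(OC)c(OC)c(OC)c3)[C@H](C=C)[C@H]2C(=O)OC)cc(OC)c1OCc1ccccc1 | intermediate
17 | 4-(1,2-dihydroxyethyl) analogue of 16 (carbinol centre undefined) | COc1cc([C@@H]2O[C@@H](c3cc(OC)c(OC)c(OC)c3)[C@H](C(O)CO)[C@H]2C(=O)OC)cc(OC)c1OCc1ccccc1 | intermediate
18 | methyl (2R,3R,4R,5R)-2-[4-(benzyloxy)-3,5-dimethoxyphenyl]-4-formyl-5-(3,4,5-trimethoxyphenyl)oxolane-3-carboxylate | COc1cc([C@@H]2O[C@@H](c3cc(OC)c(OC)c(OC)c3)[C@H](C=O)[C@H]2C(=O)OC)cc(OC)c1OCc1ccccc1 | intermediate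
19 | [(2R,3S,4S,5R)-2-[4-(benzyloxy)-3,5-dimethoxyphenyl]-5-(3,4,5-trimethoxyphenyl)oxolane-3,4-diyl]dimethanol | COc1cc([C@@H]2O[C@@H](c3cc(OC)c(OC)c(OC)c3)[C@H](CO)[C@H]2CO)cc(OC)c1OCc1ccccc1 | intermediate
20 | [(2R,3S,4S,5R)-2-(4-hydroxy-3,5-dimethoxyphenyl)-5-(3,4,5-trimethoxyphenyl)oxolane-3,4-diyl]dimethanol | COc1cc([C@@H]2O[C@@H](c3cc(OC)c(OC)c(OC)c3)[C@H](CO)[C@H]2CO)cc(OC)c1O | target

**Total step count:** 12. **Longest linear sequence:** 10 (steps 1 to 5, then 8 to 12).

**Steps most likely to fail**

**Step 8.** Ring A may settle on the wrong face at C2, through poor or inverted facial selectivity in the ring closure, so that material is lost at the separation.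
- The fallback replaces kinetic control at C2 by a late thermodynamic correction. It sets out from 6 and 10, run as in step 8 but harvested for the 2,5-cis spiro compound F1, and it comes back at 20.
- NaOMe opens F1 to the half-ester F2, which is decarboxylated in hot DMSO with no base treatment afterwards.
- In this series both aryl groups shield the same ring face. The enol should therefore be protonated from the face that carries only the vinyl group. That places the ester trans to vinyl, as in the 2,3-cis,3,4-trans ester F3.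
- OsO4 and NaIO4 take F3 through the vicinal diol F4 to the aldehyde F5, and LiAlH4 gives the diol F6.
- TIPSCl and imidazole give the bis(triisopropylsilyl) ether F7, so that no hydroxyl of the two arms can later capture the quinone methide. Hydrogenolysis then gives the phenol F8.
- Warm DBU in MeCN breaks the C2–O1 bond through the ring A quinone methide F9. Its 5-exo re-closure by the C5 hydroxyl is reversible and should collect in the all-trans phenol F10, because only there is ring A trans to the C3 arm. C3, C4 and C5 are not touched.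
- Bu4NF then gives 20.

**Step 9.** Three things may go wrong: loss of CO2 from the hindered half-acid may be slow, the oxolane may open by beta-elimination of O1 from the C3 enolate under methoxide, or the epimerisation at C3 may stall.
- The fallback replaces acid decarboxylation and alkoxide equilibration by a halide-induced dealkoxycarbonylation under neutral conditions. It sets out from 14 and comes back at 16.
- MeI and K2CO3 in DMF give the dimethyl malonate F11.
- A Krapcho reaction (LiCl, wet DMSO, 150 °C) removes one ester.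
- At that temperature C3 should equilibrate through the enol, without alkoxide, to the all-trans ester.

**Step 3.** The electron-rich aryl oxirane may be opened by titanium-assisted solvolysis with isopropanol or tartrate. Enantiomeric purity may be eroded, and the epoxy aldehyde stage that follows is fragile.
- The fallback moves the asymmetric oxidation to the end of the fragment synthesis and runs it in basic buffer. It sets out from 3 and comes back at 6.
- MnO2 in CH2Cl2 gives the cinnamaldehyde F12, and Wittig methylenation gives the diene F13.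
- A Shi epoxidation (KHSO5, K2CO3 buffer near pH 10.5, MeCN–dimethoxymethane–H2O, 0 °C) should oxidise the trans-disubstituted styrenyl alkene in preference to the terminal one.
- The D-fructose-derived ketone gives (R,R)-oxiranes from trans-alkenes, so its enantiomer, made from L-sorbose, is needed for (2S,3S)-6.

**Further compounds**
F1 | step 8 | (1R,3R,4R) C2 epimer of 13 (ring A cis to ring B) | COc1cc([C@H]2O[C@@H](c3cc(OC)c(OC)c(OC)c3)[C@H](C=C)C24C(=O)OC(C)(C)OC4=O)cc(OC)c1OCc1ccccc1
F2 | step 8 | malonic half-ester from F1 (C3 undefined) | COc1cc([C@H]2O[C@@H](c3cc(OC)c(OC)c(OC)c3)[C@H](C=C)C2(C(=O)O)C(=O)OC)cc(OC)c1OCc1ccccc1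
F3 | step 8 | methyl (2S,3R,4R,5R)-2-[4-(benzyloxy)-3,5-dimethoxyphenyl]-4-ethenyl-5-(3,4,5-trimethoxyphenyl)oxolane-3-carboxylate | COc1cc([C@H]2O[C@@H](c3cc(OC)c(OC)c(OC)c3)[C@H](C=C)[C@H]2C(=O)OC)cc(OC)c1OCc1ccccc1
F4 | step 8 | 4-(1,2-dihydroxyethyl) analogue of F3 (carbinol centre undefined) | COc1cc([C@H]2O[C@@H](c3cc(OC)c(OC)c(OC)c3)[C@H](C(O)CO)[C@H]2C(=O)OC)cc(OC)c1OCc1ccccc1
F5 | step 8 | methyl (2S,3R,4R,5R)-2-[4-(benzyloxy)-3,5-dimethoxyphenyl]-4-formyl-5-(3,4,5-trimethoxyphenyl)oxolane-3-carboxylate | COc1cc([C@H]2O[C@@H](c3cc(OC)c(OC)c(OC)c3)[C@H](C=O)[C@H]2C(=O)OC)cc(OC)c1OCc1ccccc1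
F6 | step 8 | (2S,3S,4S,5R) C2 epimer of diol 19 | COc1cc([C@H]2O[C@@H](c3cc(OC)c(OC)c(OC)c3)[C@H](CO)[C@H]2CO)cc(OC)c1OCc1ccccc1
F7 | step 8 | bis(triisopropylsilyl) ether of F6 | COc1cc([C@H]2O[C@@H](c3cc(OC)c(OC)c(OC)c3)[C@H](CO[Si](C(C)C)(C(C)C)C(C)C)[C@H]2CO[Si](C(C)C)(C(C)C)C(C)C)cc(OC)c1OCc1ccccc1
F8 | step 8 | free phenol from F7 | COc1cc([C@H]2O[C@@H](c3cc(OC)c(OC)c(OC)c3)[C@H](CO[Si](C(C)C)(C(C)C)C(C)C)[C@H]2CO[Si](C(C)C)(C(C)C)C(C)C)cc(OC)c1O
F9 | step 8 | ring-opened ring A quinone methide with free C5 hydroxyl (transient) | COC1=CC(=C[C@H](CO[Si](C(C)C)(C(C)C)C(C)C)[C@@H](CO[Si](C(C)C)(C(C)C)C(C)C)[C@@H](O)c2cc(OC)c(OC)c(OC)c2)C=C(OC)C1=O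
F10 | step 8 | (2R,3S,4S,5R) all-trans phenol, bis(triisopropylsilyl) ether of 20 | COc1cc([C@@H]2O[C@@H](c3cc(OC)c(OC)c(OC)c3)[C@H](CO[Si](C(C)C)(C(C)C)C(C)C)[C@H]2CO[Si](C(C)C)(C(C)C)C(C)C)cc(OC)c1O
F11 | step 9 | dimethyl (2S,4R,5R)-2-[4-(benzyloxy)-3,5-dimethoxyphenyl]-4-ethenyl-5-(3,4,5-trimethoxyphenyl)oxolane-3,3-dicarboxylate | COc1cc([C@@H]2O[C@@H](c3cc(OC)c(OC)c(OC)c3)[C@H](C=C)C2(C(=O)OC)C(=O)OC)cc(OC)c1OCc1ccccc1
F12 | step 3 | (E)-3,4,5-trimethoxycinnamaldehyde | COc1cc(/C=C/C=O)cc(OC)c1OC
F13 | step 3 | (E)-1-(3,4,5-trimethoxyphenyl)buta-1,3-diene | COc1cc(/C=C/C=C)cc(OC)c1OC
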